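**Plan**
Retrosynthesis: the C2–H bond is cut first (hydride to a C2 oxocarbenium ion), then O1–C2 (hemiketal between an aryl ketone and the C5 hydroxyl), then C2–C3 and C4–CH2Ar, both traced to one tandem conjugate addition–alkylation on a chiral butenolide.
Enabling feature: in the oxolane O1–C2–C3–C4–C5, C3 bears two one-carbon branches (ring C2 and the CH2OH carbon) and C4 two more (ring C5 and the benzylic CH2). The chain C5–C4–C3–CH2OH can therefore be read as a γ-butyrolactone (C5 = carbonyl, CH2OH carbon = acetal carbon) with C2 outside the ring, and because C2 and the CH2OH carbon trade ring and branch roles at C3, the 3,4-cis ether equals a 3,4-trans lactone.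
Forward: both C–C bonds are made on the preformed lactone (dithiane anion, then benzyl bromide), LiAlH4 dismantles the lactone, and the only ring of the target, the oxolane, closes when the unmasked ketone is captured by the C5 hydroxyl, before ionic reduction at C2.
Stereochemistry: the (5R) acetal of the menthyloxy butenolide (from (−)-menthol, by crystallisation) directs the dithiane anion anti (target C3), the dithianyl group directs the benzyl bromide trans (target C4), and hydride attack anti to both arms sets C2.

Key step: step 6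

Remark: the SMILES string is read as the all-cis (2R,3R,4R) oxolane, and that isomer is the one made. Target locants O1, C2 (aryl), C3 (CH2OH), C4 (benzyl), C5 are used unless "lactone" is written; menthyl = (1R,2S,5R)-2-isopropyl-5-methylcyclohexyl.

**Route**

Step 1
Reactants: 1 furfural
Product: 3 5-hydroxyfuran-2(5H)-one (racemic), via furfural endoperoxide 2 (not isolated)
Conditions: O2, hν (visible light), rose bengal (4,5,6,7-tetrachloro-2′,4′,5′,7′-tetraiodofluorescein disodium salt, cat.), MeOH, rt
Reagents that add atoms: oxygen, O=O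
Why: Dye-sensitised photo-oxygenation, in which singlet oxygen adds [4+2] across the furan diene and methanol cleaves endoperoxide 2 with loss of the formyl carbon as methyl formate; no stereocentre is controlled, and 3 is racemic and labile at C5.

Step 2
Reactants: 3 5-hydroxyfuran-2(5H)-one; 4 (−)-menthol
Product: 5 (5R)-5-[(1R,2S,5R)-menthyloxy]furan-2(5H)-one
Conditions: (+)-camphor-10-sulfonic acid (cat.), toluene, reflux, Dean–Stark; crystallisation from petroleum ether at −20 °C; mother liquor re-equilibrated with acid and recrystallised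
Reagents that add atoms: none
Why: Acid-catalysed acetalisation of a pseudo-acid lactol with azeotropic removal of water gives both C5 epimers, which interconvert under the acid, and the (5R) epimer is withdrawn by crystallisation (crystallisation-driven resolution of a labile acetal centre), so C5 is fixed by the menthol configuration.

Step 3
Reactants: 6 3,4,5-trimethoxybenzaldehyde
Product: 7 2-(3,4,5-trimethoxyphenyl)-1,3-dithiane
Conditions: propane-1,3-dithiol, BF3·OEt2 (cat.), CH2Cl2, 0 °C → rt
Reagents that add atoms: propane-1,3-dithiol, SCCCS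
Why: Lewis acid catalysed dithioacetalisation of an aromatic aldehyde, which turns the formyl carbon into a masked acyl anion (umpolung).

Step 4
Reactants: 8 2,4,5-trimethoxybenzaldehyde
Product: 9 (2,4,5-trimethoxyphenyl)methanol
Conditions: NaBH4, MeOH, 0 °C → rt
Reagents that add atoms: none
Why: Borohydride reduction of an aromatic aldehyde to the benzylic alcohol.

Step 5
Reactants: 9 (2,4,5-trimethoxyphenyl)methanol
Product: 10 2,4,5-trimethoxybenzyl bromide
Conditions: PBr3, Et2O, 0 °C; used at once in step 6 without chromatography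
Reagents that add atoms: phosphorus tribromide, BrP(Br)Br
Why: Bromination of a benzylic alcohol with PBr3 (SN2 displacement of a phosphite ester by bromide); the electron-rich bromide is prone to self-condensation and is therefore not stored.

Step 6
Reactants: 7 2-(3,4,5-trimethoxyphenyl)-1,3-dithiane; 5 (5R)-5-[(1R,2S,5R)-menthyloxy]furan-2(5H)-one; 10 2,4,5-trimethoxybenzyl bromide
Product: 13 (3R,4R,5R)-5-[(1R,2S,5R)-menthyloxy]-3-(2,4,5-trimethoxybenzyl)-4-[2-(3,4,5-trimethoxyphenyl)-1,3-dithian-2-yl]dihydrofuran-2(3H)-one, via lithiated dithiane 11 (not isolated), via lithium lactone enolate 12 (not isolated)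
Conditions: 7, n-BuLi, THF, −78 → −20 °C; 5, THF, −78 °C; then 10, DMPU (N,N′-dimethylpropyleneurea), −78 → 0 °C; aq. NH4Cl
Reagents that add atoms: none
Why: n-BuLi removes the benzylic dithiane proton of 7, and the soft, aryl- and sulfur-stabilised carbanion 11 adds in a Michael fashion to lactone C4 of butenolide 5 (the C2–C3 bond of the target), leaving lithium enolate 12, which is C-benzylated at lactone C3 by bromide 10 in an SN2 step (the C4–CH2Ar bond of the target). The closest known reaction type is the tandem conjugate addition–enolate alkylation of 5-alkoxyfuran-2(5H)-ones with lithiated aryl dithioacetals and benzylic halides, the usual entry to dibenzylbutyrolactone lignans. No ring is closed: two C–C bonds are added to a lactone that already exists. The stereocentre at lactone C4 (target C3) is controlled by the C5 acetal, the nucleophile entering the face anti to the menthyloxy group, and the stereocentre at lactone C3 (target C4) by the bulky dithianyl group just installed, the electrophile entering trans to it, which gives the (3R,4R,5R) trans,trans lactone. The step needs 1,4- over 1,2-addition, which the delocalised and hindered 2-aryl dithiane anion secures, and anti/trans diastereoselection, which the single (5R) acetal configuration of 5 and the size of the dithianyl group secure; DMPU and low temperature favour C-alkylation over retro-Michael cleavage.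

Step 7
Reactants: 13 the trans,trans lactone
Product: 14 (2R,3R)-2-(2,4,5-trimethoxybenzyl)-3-[2-(3,4,5-trimethoxyphenyl)-1,3-dithian-2-yl]butane-1,4-diol
Conditions: LiAlH4 (excess), THF, 0 °C → rt; H2O, aq. NaOH work-up
Reagents that add atoms: none
Why: Hydride reduction of a γ-alkoxy lactone to the 1,4-diol, in which the lactone carbonyl is reduced, the ring-opened hemiacetal expels menthoxide and the carbon so released is reduced as well, while the dithioacetal, the aryl ethers and both stereocentres stay untouched.

Step 8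
Reactants: 14 the dithianyl diol
Product: 16 (3R,4R)-3-(hydroxymethyl)-4-(2,4,5-trimethoxybenzyl)-2-(3,4,5-trimethoxyphenyl)oxolan-2-ol (both C2 anomers), via open-chain hydroxy ketone 15 (not isolated)
Conditions: Hg(ClO4)2·3H2O, CaCO3, THF/H2O (5:1), 0 °C
Reagents that add atoms: water, O
Why: Thiophilic metal-assisted hydrolysis of a dithioacetal under carbonate buffer frees aryl ketone 15, whose γ-hydroxyl adds at once to close the oxolane as the cyclic hemiketal (5-exo-trig; the other hydroxyl could only give an oxetane), which takes the carbonyl away from the epimerisable C3 centre, while the non-oxidising conditions spare both trimethoxyarene rings.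

Step 9
Reactants: 16 the cyclic hemiketal
Product: 18 [(2R,3R,4R)-4-(2,4,5-trimethoxybenzyl)-2-(3,4,5-trimethoxyphenyl)oxolan-3-yl]methanol (target), via cyclic oxocarbenium ion 17 (not isolated)
Conditions: Et3SiH (excess), then BF3·OEt2, CH2Cl2, −78 → −30 °C; aq. NaHCO3
Reagents that add atoms: none
Why: Ionic hydrogenation (Lewis acid–silane reductive deoxygenation of a cyclic hemiketal), in which BF3 ionises the anomeric hydroxyl to aryl-stabilised oxocarbenium ion 17 and Et3SiH, already present in excess, transfers hydride to the face opposite the cis C3 and C4 arms, so that C2 is set (2R) with the aryl group cis to both, the cold, silane-rich medium disfavouring proton loss from C3.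

**Compound list**
1 | furfural | O=Cc1ccco1 | starting material
2 | 2,3,7-trioxabicyclo[2.2.1]hept-5-ene-1-carbaldehyde (furfural endoperoxide, racemic) | O=CC12OOC(C=C1)O2 | intermediate
3 | 5-hydroxyfuran-2(5H)-one (racemic) | O=C1C=CC(O)O1 | intermediate
4 | (−)-menthol, (1R,2S,5R)-2-isopropyl-5-methylcyclohexan-1-ol | CC(C)[C@@H]1CC[C@@H](C)C[C@H]1O | starting material
5 | (5R)-5-[(1R,2S,5R)-menthyloxy]furan-2(5H)-one | O=C1C=C[C@H](O[C@@H]2C[C@H](C)CC[C@H]2C(C)C)O1 | intermediate
6 | 3,4,5-trimethoxybenzaldehyde | COc1cc(C=O)cc(OC)c1OC | starting material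
7 | 2-(3,4,5-trimethoxyphenyl)-1,3-dithiane | COc1cc(C2SCCCS2)cc(OC)c1OC | intermediate
8 | 2,4,5-trimethoxybenzaldehyde | COc1cc(OC)c(OC)cc1C=O | starting material
9 | (2,4,5-trimethoxyphenyl)methanol | COc1cc(OC)c(OC)cc1CO | intermediate
10 | 2,4,5-trimethoxybenzyl bromide | COc1cc(OC)c(OC)cc1CBr | intermediate
11 | 2-lithio-2-(3,4,5-trimethoxyphenyl)-1,3-dithiane | [Li]C1(c2cc(OC)c(OC)c(OC)c2)SCCCS1 | intermediate
12 | lithium (4R,5R)-5-[(1R,2S,5R)-menthyloxy]-4-[2-(3,4,5-trimethoxyphenyl)-1,3-dithian-2-yl]-4,5-dihydrofuran-2-olate | [Li]OC1=C[C@@H](C2(c3cc(OC)c(OC)c(OC)c3)SCCCS2)[C@H](O[C@@H]2C[C@H](C)CC[C@H]2C(C)C)O1 | intermediate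
13 | (3R,4R,5R)-5-[(1R,2S,5R)-menthyloxy]-3-(2,4,5-trimethoxybenzyl)-4-[2-(3,4,5-trimethoxyphenyl)-1,3-dithian-2-yl]dihydrofuran-2(3H)-one | O=C1O[C@@H](O[C@@H]2C[C@H](C)CC[C@H]2C(C)C)[C@H](C2(c3cc(OC)c(OC)c(OC)c3)SCCCS2)[C@H]1Cc1cc(OC)c(OC)cc1OC | intermediate
14 | (2R,3R)-2-(2,4,5-trimethoxybenzyl)-3-[2-(3,4,5-trimethoxyphenyl)-1,3-dithian-2-yl]butane-1,4-diol | COc1cc(OC)c(OC)cc1C[C@@H](CO)[C@H](CO)C1(c2cc(OC)c(OC)c(OC)c2)SCCCS1 | intermediate
15 | (2R,3R)-4-hydroxy-2-(hydroxymethyl)-3-(2,4,5-trimethoxybenzyl)-1-(3,4,5-trimethoxyphenyl)butan-1-one | COc1cc(OC)c(OC)cc1C[C@@H](CO)[C@H](CO)C(=O)c1cc(OC)c(OC)c(OC)c1 | intermediate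
16 | (3R,4R)-3-(hydroxymethyl)-4-(2,4,5-trimethoxybenzyl)-2-(3,4,5-trimethoxyphenyl)oxolan-2-ol (both C2 anomers) | COc1cc(OC)c(OC)cc1C[C@H]1COC(O)(c2cc(OC)c(OC)c(OC)c2)[C@H]1CO | intermediate
17 | (3R,4R)-3-(hydroxymethyl)-4-(2,4,5-trimethoxybenzyl)-2-(3,4,5-trimethoxyphenyl)-4,5-dihydro-3H-furan-1-ium | COc1cc(OC)c(OC)cc1C[C@H]1C[O+]=C(c2cc(OC)c(OC)c(OC)c2)[C@H]1CO | intermediate
18 | [(2R,3R,4R)-4-(2,4,5-trimethoxybenzyl)-2-(3,4,5-trimethoxyphenyl)oxolan-3-yl]methanol | COc1cc(OC)c(OC)cc1C[C@H]1CO[C@@H](c2cc(OC)c(OC)c(OC)c2)[C@H]1CO | target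

**Count**
Total steps: 9. Longest linear sequence: 6 steps (1 → 3 → 5 → 13 → 14 → 16 → 18; the branch from 8 is equally long).

**Steps most likely to fail**

Step 9. The oxocarbenium ion may lose the C3 proton faster than it takes hydride, so that C3 equilibrates through the cyclic enol ether toward the 3,4-trans series, or hydride may reach both faces. The fallback sets out from 16 and makes the enol ether on purpose. Mild dehydration (pyridinium p-toluenesulfonate, 4 Å molecular sieves, toluene, 50 °C) should give [(4R)-4-(2,4,5-trimethoxybenzyl)-2-(3,4,5-trimethoxyphenyl)-4,5-dihydrofuran-3-yl]methanol F1. Heterogeneous cis-hydrogenation (H2, Rh/Al2O3, EtOAc) should then deliver both hydrogens to C2 and C3 from the face opposite the C4 benzyl group, leaving aryl and CH2OH cis to it, and the route is rejoined at 18.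

Step 6. Benzylation of the crowded enolate may be outrun by self-condensation of the labile bromide or by retro-Michael loss of the dithiane anion on warming, so that unalkylated lactone is returned. The fallback sets out from 7 and 5 (enolate 12 generated as before) and traps 12 at −78 °C with the stable aldehyde 8 in an aldol reaction, the aldehyde entering trans to the dithianyl group. This should give (3S,4R,5R)-3-[hydroxy(2,4,5-trimethoxyphenyl)methyl]-5-[(1R,2S,5R)-menthyloxy]-4-[2-(3,4,5-trimethoxyphenyl)-1,3-dithian-2-yl]dihydrofuran-2(3H)-one F2 (carbinol epimers). Acylation with 1,1′-thiocarbonyldiimidazole (4-(dimethylamino)pyridine cat., CH2Cl2) should give its O-(imidazol-1-ylcarbonothioyl) derivative F3. Barton–McCombie deoxygenation (Bu3SnH, 2,2′-azobis(2-methylpropionitrile), toluene, 80 °C) removes the benzylic oxygen without touching lactone C3, and the route is rejoined at 13.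

Step 8. Hydrolysis of the hindered aryl dithioacetal on the polar diol may be slow, and the transient β-hydroxy ketone may epimerise at C3 or eliminate water before the hemiketal closes. The fallback sets out from 13 and unmasks the ketone at the lactone stage, where the trans,trans arrangement is the stable one. HgO, BF3·OEt2, aq. THF should give (3R,4R,5R)-5-[(1R,2S,5R)-menthyloxy]-3-(2,4,5-trimethoxybenzyl)-4-(3,4,5-trimethoxybenzoyl)dihydrofuran-2(3H)-one F4. LiAlH4 should reduce this to (2R,3R)-2-[hydroxy(3,4,5-trimethoxyphenyl)methyl]-3-(2,4,5-trimethoxybenzyl)butane-1,4-diol F5 (carbinol epimers, of no consequence). Chemoselective benzylic oxidation with MnO2 (CH2Cl2, rt) restores the aryl ketone, which closes to the hemiketal, and the route is rejoined at 16.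

Further compounds
F1 | step 9 | [(4R)-4-(2,4,5-trimethoxybenzyl)-2-(3,4,5-trimethoxyphenyl)-4,5-dihydrofuran-3-yl]methanol | COc1cc(OC)c(OC)cc1C[C@H]1COC(c2cc(OC)c(OC)c(OC)c2)=C1CO
F2 | step 6 | (3S,4R,5R)-3-[hydroxy(2,4,5-trimethoxyphenyl)methyl]-5-[(1R,2S,5R)-menthyloxy]-4-[2-(3,4,5-trimethoxyphenyl)-1,3-dithian-2-yl]dihydrofuran-2(3H)-one (carbinol epimers) | O=C1O[C@@H](O[C@@H]2C[C@H](C)CC[C@H]2C(C)C)[C@H](C2(c3cc(OC)c(OC)c(OC)c3)SCCCS2)[C@H]1C(O)c1cc(OC)c(OC)cc1OC
F3 | step 6 | O-(imidazol-1-ylcarbonothioyl) derivative of F2 | O=C1O[C@@H](O[C@@H]2C[C@H](C)CC[C@H]2C(C)C)[C@H](C2(c3cc(OC)c(OC)c(OC)c3)SCCCS2)[C@H]1C(OC(=S)n2ccnc2)c1cc(OC)c(OC)cc1OC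
F4 | step 8 | (3R,4R,5R)-5-[(1R,2S,5R)-menthyloxy]-3-(2,4,5-trimethoxybenzyl)-4-(3,4,5-trimethoxybenzoyl)dihydrofuran-2(3H)-one | O=C1O[C@@H](O[C@@H]2C[C@H](C)CC[C@H]2C(C)C)[C@H](C(=O)c2cc(OC)c(OC)c(OC)c2)[C@H]1Cc1cc(OC)c(OC)cc1OC
F5 | step 8 | (2R,3R)-2-[hydroxy(3,4,5-trimethoxyphenyl)methyl]-3-(2,4,5-trimethoxybenzyl)butane-1,4-diol (carbinol epimers) | COc1cc(OC)c(OC)cc1C[C@@H](CO)[C@H](CO)C(O)c1cc(OC)c(OC)c(OC)c1
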